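## Retrosynthetic overview

1. The target (2R,3R)-trans-dihydroflavonol comes from a late-stage double cross-metathesis (allyl to prenyl) of the 8,3'-diallyl analogue. This keeps acid-labile o-prenylphenols and prenyl alkenes out of every earlier step.
2. The C ring is formed last, by fluoride-triggered desilylation of the 2'-OH and 6-endo benzylic opening of a trans-α,β-epoxy aryl ketone. C2 is set by inversion at the benzylic epoxide carbon, and C3 is the retained epoxide α-carbon.
3. The epoxy ketone is made by adding an aryllithium (from an aryl bromide) to a Weinreb glycidamide. The glycidamide is derived from a Sharpless asymmetric epoxidation of a cinnamyl alcohol, which sets both stereocentres in one catalytic step.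
4. The B-ring allyl group comes from an aryl allyl ether Claisen rearrangement. The A-ring allyl group comes from directed lithiation and allylation of 1,3-dimethoxybenzene. No Claisen–Schmidt chalcone is used.

**Assumptions:** the target is read from the SMILES as (2R,3R), the trans isomer. 1,3-Dimethoxybenzene and methyl (E)-4-hydroxycinnamate are commercial, as are the common reagents.

## Route

**Step 1**
Reactants: 1, 1,3-dimethoxybenzene
Product: 2, 2-allyl-1,3-dimethoxybenzene
Conditions: n-BuLi, THF, 0 °C to rt, 2 h; then allyl bromide, CuI (cat.), –20 °C to rt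
Reagents that add atoms: allyl bromide, C=CCBr
Why: The C2 proton between the two OMe groups is the most acidic, so directed ortho-metalation followed by SN2 allylation puts the allyl group exactly at the future C8.

**Step 2**
Reactants: 2
Product: 3, 2-allyl-4-bromo-1,3-dimethoxybenzene
Conditions: NBS (1.0 equiv), MeCN, 0 °C to rt
Reagents that add atoms: N-bromosuccinimide, BrN1C(=O)CCC1=O
Why: Electrophilic aromatic bromination occurs at C4, which is ortho to one OMe and para to the other. It is much faster than attack on the monosubstituted allyl alkene. This bromide becomes the future C4a.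

**Step 3**
Reactants: 3
Product: 4, 2-allyl-4-bromobenzene-1,3-diol
Conditions: BBr3 (3 equiv), CH2Cl2, –78 °C to 0 °C; aqueous quench
Reagents that add atoms: none
Why: BBr3 cleaves aryl methyl ethers. At low temperature the aryl bromide and the terminal alkene survive.

**Step 4**
Reactants: 4
Product: 5, 2-allyl-4-bromo-1,3-bis(tert-butyldimethylsilyloxy)benzene
Conditions: TBSCl (2.4 equiv), imidazole, DMF, rt
Reagents that add atoms: tert-butyldimethylsilyl chloride, CC(C)(C)[Si](C)(C)Cl
Why: Silyl ethers withstand the aryllithium step and can later be removed with fluoride under non-acidic conditions. The freed 2'-O then acts as the cyclising nucleophile.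

**Step 5**
Reactants: 6, methyl (E)-4-hydroxycinnamate
Product: 7, methyl (E)-3-(4-allyloxyphenyl)acrylate
Conditions: allyl bromide, K2CO3, acetone, reflux
Reagents that add atoms: allyl bromide, C=CCBr
Why: Williamson O-allylation of the phenol.

**Step 6**
Reactants: 7
Product: 8, methyl (E)-3-(3-allyl-4-hydroxyphenyl)acrylate
Conditions: PhNEt2, 200–210 °C (or neat, microwave), 1 h
Reagents that add atoms: none
Why: Aromatic Claisen [3,3] rearrangement moves the allyl group to the ortho position, which becomes C3' after the later cross-metathesis. The (E)-cinnamate is untouched.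

**Step 7**
Reactants: 8
Product: 9, methyl (E)-3-[3-allyl-4-(TBSO)phenyl]acrylate
Conditions: TBSCl, imidazole, DMF, rt
Reagents that add atoms: tert-butyldimethylsilyl chloride, CC(C)(C)[Si](C)(C)Cl
Why: Protecting the phenol is necessary for DIBAL reduction, the Ti-mediated epoxidation and the aryllithium step.

**Step 8**
Reactants: 9
Product: 10, (E)-3-[3-allyl-4-(TBSO)phenyl]prop-2-en-1-ol
Conditions: DIBAL-H (2.5 equiv), CH2Cl2, –78 °C to 0 °C
Reagents that add atoms: none
Why: 1,2-Reduction of the cinnamate ester gives the allylic alcohol required for Sharpless epoxidation. The aryl silyl ether, terminal alkene and (E)-olefin are untouched.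

**Step 9**
Reactants: 10
Product: 11, {(2S,3S)-3-[3-allyl-4-(TBSO)phenyl]oxiran-2-yl}methanol
Conditions: Ti(OiPr)4 (10 mol%), L-(+)-diethyl tartrate (12 mol%), TBHP (anhydrous, 2 equiv), 4 Å MS, CH2Cl2, –20 °C
Reagents that add atoms: tert-butyl hydroperoxide, CC(C)(C)OO (oxygen source)
Why: Sharpless asymmetric epoxidation is selective for the allylic alcohol, not the isolated terminal alkene. L-(+)-DET gives the (2S,3S) trans-epoxide, setting both stereocentres of the final C2 and C3.

**Step 10**
Reactants: 11
Product: 12, (2R,3S)-3-[3-allyl-4-(TBSO)phenyl]oxirane-2-carboxylic acid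
Conditions: TEMPO (10 mol%), NaClO2 (2 equiv), NaOCl (2 mol%), MeCN / pH 6.7 phosphate buffer, 35 °C
Reagents that add atoms: sodium chlorite, [Na+].[O-]Cl=O (oxygen source)
Why: Buffered TEMPO/chlorite oxidation (Zhao–Miller) takes the primary alcohol to the carboxylic acid under near-neutral conditions, so the acid-sensitive benzylic epoxide survives. No stereocentre is touched. The descriptor at C2 changes from S to R only because the CIP priorities change.

**Step 11**
Reactants: 12
Product: 13, (2R,3S)-3-[3-allyl-4-(TBSO)phenyl]-N-methoxy-N-methyloxirane-2-carboxamide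
Conditions: MeNHOMe·HCl, EDC·HCl, HOBt, N-methylmorpholine, CH2Cl2, 0 °C to rt
Reagents that add atoms: N,O-dimethylhydroxylamine, CNOC
Why: Carbodiimide amide coupling gives the Weinreb amide, an acyl donor that avoids over-addition in the next step.

**Step 12**
Reactants: 5, aryl bromide; 13, Weinreb glycidamide
Product: 14, [(2R,3S)-3-(3-allyl-4-TBSO-phenyl)oxiran-2-yl][3-allyl-2,4-bis(TBSO)phenyl]methanone
Conditions: 5 (1.6 equiv), t-BuLi (3.2 equiv), THF, –78 °C, 15 min; then 13 (1.0 equiv), –78 °C, 1 h; aq. NH4Cl
Reagents that add atoms: none
Why: Br/Li exchange gives the aryllithium, which adds to the Weinreb amide and collapses to the ketone on work-up through the stable chelated tetrahedral intermediate (Weinreb ketone synthesis). The epoxide stereocentres are not touched.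

**Step 13**
Reactants: 14
Product: 15, (2R,3R)-8,3'-diallyl-3,7,4'-trihydroxyflavanone (8,3'-diallyl-7,4'-dihydroxy-dihydroflavonol)
Conditions: TBAF (2.2 equiv), THF, –20 °C, 20 min; then TBAF (1.3 equiv), 0 °C, 20 min; quench with aq. NH4Cl
Reagents that add atoms: none
Why: Fluoride removes the more labile silyl ethers on the electron-poor A ring first, and the 2'-phenoxide opens the epoxide intramolecularly at the benzylic carbon (6-endo-tet) with inversion. This sets C2 as R, while C3 keeps its R configuration, and the trans epoxide gives the trans ring. The B-ring silyl ether is then removed.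
Proposed new method: the mechanism is an Algar–Flynn–Oyamada-type 6-endo opening of a 2'-hydroxychalcone epoxide, here triggered by in situ desilylation rather than by base and H2O2; the benzylic carbon is activated by the p-OSiR3 (later p-OH) aryl group, which favours 6-endo attack over 5-exo attack at the α-carbon.

**Step 14**
Reactants: 15
Product: 16, 3-hydroxyglabrol, (2R,3R)-3,7,4'-trihydroxy-8,3'-diprenylflavanone
Conditions: Hoveda–Grubbs II (5 mol%), 2-methyl-2-butene (30 equiv), 1,4-benzoquinone (10 mol%), CH2Cl2, 40 °C, sealed tube, 16 h
Reagents that add atoms: 2-methyl-2-butene, CC=C(C)C (supplies the =CMe2 terminus)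
Why: Cross-metathesis of each terminal allyl arene with excess trisubstituted alkene gives the prenyl arene, releasing ethylene and propene. Benzoquinone suppresses Ru–H isomerisation to propenyl. The stereocentres are not involved.
Proposed new method: the closest precedent is the standard CM conversion of allylarenes to prenylarenes. It is applied here to a free polyphenolic, α-hydroxy-ketone dihydroflavonol that could chelate or poison the Ru catalyst.

## Compound list

1 | 1,3-dimethoxybenzene | COc1cccc(OC)c1 | starting material
2 | 2-allyl-1,3-dimethoxybenzene | C=CCc1c(OC)cccc1OC | intermediate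
3 | 2-allyl-4-bromo-1,3-dimethoxybenzene | C=CCc1c(OC)ccc(Br)c1OC | intermediate
4 | 2-allyl-4-bromobenzene-1,3-diol | C=CCc1c(O)ccc(Br)c1O | intermediate
5 | 2-allyl-4-bromo-1,3-bis(TBSO)benzene | C=CCc1c(O[Si](C)(C)C(C)(C)C)ccc(Br)c1O[Si](C)(C)C(C)(C)C | intermediate
6 | methyl (E)-3-(4-hydroxyphenyl)acrylate | COC(=O)/C=C/c1ccc(O)cc1 | starting material
7 | methyl (E)-3-(4-allyloxyphenyl)acrylate | COC(=O)/C=C/c1ccc(OCC=C)cc1 | intermediate
8 | methyl (E)-3-(3-allyl-4-hydroxyphenyl)acrylate | COC(=O)/C=C/c1ccc(O)c(CC=C)c1 | intermediate
9 | methyl (E)-3-[3-allyl-4-(TBSO)phenyl]acrylate | COC(=O)/C=C/c1ccc(O[Si](C)(C)C(C)(C)C)c(CC=C)c1 | intermediate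
10 | (E)-3-[3-allyl-4-(TBSO)phenyl]prop-2-en-1-ol | OC/C=C/c1ccc(O[Si](C)(C)C(C)(C)C)c(CC=C)c1 | intermediate
11 | {(2S,3S)-3-[3-allyl-4-(TBSO)phenyl]oxiran-2-yl}methanol | OC[C@@H]1O[C@H]1c1ccc(O[Si](C)(C)C(C)(C)C)c(CC=C)c1 | intermediate
12 | (2R,3S)-3-[3-allyl-4-(TBSO)phenyl]oxirane-2-carboxylic acid | OC(=O)[C@@H]1O[C@H]1c1ccc(O[Si](C)(C)C(C)(C)C)c(CC=C)c1 | intermediate
13 | (2R,3S)-Weinreb amide of 12 | CON(C)C(=O)[C@@H]1O[C@H]1c1ccc(O[Si](C)(C)C(C)(C)C)c(CC=C)c1 | intermediate
14 | (2R,3S)-epoxy aryl ketone (three TBS groups, two allyl groups) | C=CCc1c(O[Si](C)(C)C(C)(C)C)ccc(C(=O)[C@@H]2O[C@H]2c2ccc(O[Si](C)(C)C(C)(C)C)c(CC=C)c2)c1O[Si](C)(C)C(C)(C)C | intermediate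
15 | (2R,3R)-8,3'-diallyl-3,7,4'-trihydroxyflavanone | C=CCc1cc([C@H]2Oc3c(ccc(O)c3CC=C)C(=O)[C@@H]2O)ccc1O | intermediate
16 | 3-hydroxyglabrol | CC(C)=CCc1cc([C@H]2Oc3c(ccc(O)c3CC=C(C)C)C(=O)[C@@H]2O)ccc1O | target

## Totals

Total steps: 14. Longest linear sequence: 10 steps, from 6 to 16.

## Three steps most likely to fail

1. **Step 13 (desilylation and 6-endo cyclisation).** 5-exo attack at the α-carbon can give aurone-type benzofuranones, and basic fluoride can epimerise or ring-open the product.
   Fallback: reverse the order of bond formation. Open epoxide 13 intermolecularly at the benzylic carbon with the mono-silylated phenol from 4 (Lewis-acid or base promoted, with inversion). Protect the C3-OH as a silyl ether. Then close the C4–C4a bond by Parham cyclisation of the aryl bromide onto the Weinreb amide (t-BuLi, –78 °C).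

2. **Step 14 (late-stage double cross-metathesis).** The free phenols and α-hydroxy ketone may poison the Ru catalyst, and mono-prenyl or isomerised products may form.
   Fallback: install the prenyl groups on the fragments instead. Run cross-metathesis on 5 and on 10 (or 9), and carry the prenyl groups through the acid-free sequence, so the final step is the fluoride cyclisation. If Ti/TBHP proves unselective for the prenylated substrate, use a prenyl-free epoxidation substrate.

3. **Step 12 (aryllithium addition to the epoxy Weinreb amide).** The ortho-silyloxy aryllithium can undergo O→C silyl migration, or it can deprotonate or open the epoxide.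
   Fallback: change the acyl equivalent. Oxidise epoxy alcohol 11 to the epoxy aldehyde with Dess–Martin periodinane, add the aryllithium from 5, and oxidise the resulting diastereomeric epoxy carbinols with Dess–Martin periodinane to 14. This avoids the Weinreb amide and epoxy acid entirely.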